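**Numbering used throughout.** C1 is the bridgehead next to CMe2. C2–C3–C4 is the enolised triketone bridge, and C3 carries the benzoyl carbon. C5 is the other bridgehead, C6 is CH2, C7 is CH(prenyl), C8 is CMe2 and C9 is the bridging C=O. In this numbering and in the drawn tautomer the target 16 is (1S,5R,7S), with the C7 prenyl group endo (7-epi-clusianone series).

## The problem

1. Target 16 is a bicyclo[3.3.1]nonane-2,4,9-trione. A cyclohexanone ring (C1, C8, C7, C6, C5, C9) and a 2-benzoyl-cyclohexane-1,3,5-trione ring (C1–C5, C9) share the unit C1–C9–C5.
2. Both bridgeheads are quaternary and prenylated. C1 is also bonded to quaternary C8, so C1–C8 is the bond that resists closure.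
3. C1 and C5 are tied to each other by the bridge and count as one stereochemical element. C7 is the second.
4. The C7 prenyl group points towards C3, cis to C2 and C4 on the cyclohexanone ring. This is the contra-steric orientation. A ring closure through a chair, or any carbon reagent that attacks C7 of the finished cage, gives the exo epimer instead.
5. Three trisubstituted alkenes forbid hydrogenation, strong acid, electrophilic oxidants and long-lived radicals. The chelated enol is a fairly strong acid and consumes one equivalent of every base or hydride.
6. The enabling feature is a latent mirror plane through C3, C7 and C9. It exchanges C1/C5, C2/C4, C6/C8 and the two bridgehead prenyl groups.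
7. Only the two methyl groups on C8 break this plane, so the chirality of 16 lies entirely in C8Me2 versus C6H2.
8. If C7 is a carbonyl group and C8 is still CH2, the cage is meso. C6–H and C8–H are then enantiotopic, and they are the only enolisable hydrogens, because C1 and C5 are quaternary and C3 is fully substituted.

## Retrosynthesis

**16 ⇒ 13 + 14.**
- Bonds cut: C7–H, and the CH2–CH= bond inside the C7 prenyl group.
- The neighbouring cut, C7–CH2, would require carbon to enter the endo face of C7, which the C3 bridge closes.
- One bond further out, the carbon already sits on C7 as an exocyclic methylene. The small partner, hydrogen, then comes from the open exo face and pushes the side arm endo.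
- Compound 13 has no C7 stereocentre and four carbons fewer.
- The forward reaction needs an anti-Markovnikov hydrometalation that prefers the one 1,1-disubstituted alkene over two prenyl groups. An sp3–sp2 coupling with 14 follows.

**13 ⇒ 12.**
- The C7=CH2 group is traced back to C7=O.
- A ketone is chosen over other methylene precursors because it is the only group at C7 that also activates C8, the carbon that still has to be built up.
- The forward methylenation must pick C7, which has one quaternary neighbour, over C9, which has two, and over the triketone, which is masked as its enolate.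

**12 ⇒ 10.**
- Bonds cut: one C8–CH3 bond, and one C–H bond of the other methyl group.
- Two successive enolate methylations are rejected. After the first, kinetic deprotonation would move to C6, and the more substituted enolate is strained against the C1 substituents.
- The α-methylene ketone 10 stores the first carbon. On conjugate hydride addition it gives the C7–C8 enolate regiospecifically, ready for a methyl electrophile.

**10 ⇒ 6.**
- Bond cut: C8=CH2. Removing this carbon restores the mirror plane, so 6 is meso. It has no gem-dimethyl group and no stereochemical information that needs control.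
- The forward reaction must tell C8–H from C6–H. This is a selection between enantiotopic groups by a chiral lithium amide, followed by one-carbon trapping.
- This single event defines the absolute sense of both quaternary bridgeheads without making a bond to either.

**6 ⇒ 3 + 4.**
- Bonds cut: C5–C6 and C1–C8.
- Cuts at C1–C2/C4–C5 or at C9 would discard the aromatic ring. That ring already holds six of the nine core carbons, all three ring oxygens, the benzoyl group and both bridgehead prenyl groups.
- Because C8 is still CH2, both new bonds go to primary, SN2-activated carbons. The vicinal quaternary problem is postponed to a methylation.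
- The three-carbon unit 4 is symmetric, so there is no regiochemical question. The bridge enforces cis bridgeheads.

**3 ⇒ 1 + 2.**
- Bonds cut: the two aryl–CH2 bonds. Twofold C-prenylation of 1 uses its only two ring C–H positions.

## Roads not taken

**Alternative 1:** the most obvious road.
- The cut is at C1–C2 and C4–C5. The forward key step is an α,α′-annulation of the cyclohexanone enol ether A1 with a malonyl dielectrophile, followed by C3-benzoylation.
- The three-carbon bridge must span C1 and C5 diaxially, so it comes in on the ring face opposite the C7 prenyl group. The product is the 7-exo epimer A2, not 16.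
- A1 also needs its own asymmetric synthesis: the C7 stereocentre, the gem-dimethyl group and two prenylations. The benzoyl group still has to be added afterwards.
- The chosen plan avoids the facial conflict because C7 is sp2 while the cage is made.

**Alternative 2:** the biomimetic road.
- The cut is at C1–C8 only. The forward key step is a cation–enol cyclisation of the C5-lavandulyl dienone A3.
- The relative configuration C5/C7 would have to be set in an open-chain alkylation with a β-branched primary electrophile, without cyclic control.
- The tertiary cation has to be formed by acid next to three prenyl groups.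
- For the endo series the closure needs an axial C7 prenyl group or a boat. O-closure to a pyran and a 1,2-hydride shift from C7 therefore have time to compete.
- The bond is formed between two fully substituted carbons. In the chosen plan the same bond is a primary SN2 reaction.

**Alternative 3:** the same two bonds with an unsymmetrical partner.
- The cut is at C1–C8 and C5–C6, as in the chosen plan. The partner is the unsymmetrical Michael dielectrophile A5, which already carries the gem-dimethyl group. Addition–elimination and then Michael closure on 3 give the 7-formyl cage A4.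
- C1–C8 is then made by attack on a β,β-disubstituted acceptor carbon.
- Absolute control must be exerted on a flat phenolate by ion pairing alone.
- The formyl group is epimerisable and rests exo. Several more steps are needed to homologate CHO to prenyl and to invert C7.
- The symmetric unit 4 removes the first two problems. The C7 ketone gives direct access to the methylene group that solves the third.

Key step: step 3

Remark 1: every 2-acyl-1,3-diketone unit is written as the exocyclic enol of the given SMILES; tautomer exchange is fast, so the enol geometry is a drawing convention and is left open for meso compounds and for salts.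

Remark 2: the sense of induction of the amide in this cage cannot be derived with certainty from monocyclic models; its two enantiomers are equally available, and the one that removes C8–H rather than C6–H is used.

## Steps

Step 1
Reactants: 1 2,4,6-trihydroxybenzophenone; 2 prenyl bromide (1-bromo-3-methylbut-2-ene)
Product: 3 [2,4,6-trihydroxy-3,5-bis(3-methylbut-2-enyl)phenyl](phenyl)methanone
Conditions: 2 (2.1 equiv), KOH, H2O, 0 °C → rt
Reagents that add atoms: none
Why: Twofold C-alkylation of the phloroglucinolate; in water the oxygens are hydrogen-bonded and the soft allylic halide goes to the two free ring carbons. Stoichiometry and low temperature stop the reaction before dearomatisation, and no stereocentre is formed.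

Step 2
Reactants: 3 [2,4,6-trihydroxy-3,5-bis(3-methylbut-2-enyl)phenyl](phenyl)methanone; 4 1,3-dichloroacetone
Product: 6 meso-(1R,5S)-3-[hydroxy(phenyl)methylidene]-1,5-bis(3-methylbut-2-enyl)bicyclo[3.3.1]nonane-2,4,7,9-tetraone, via chloroketone 5 (not isolated)
Conditions: LiHMDS (3.0 equiv), THF, −78 → 0 °C; 4 (1.0 equiv), Bu4NI (10 mol %), 0 → 45 °C; 1 M HCl
Reagents that add atoms: none
Why: Double C-alkylative dearomatisation ([3+3] annulation): a prenylated ring carbon of the lithium phenolate displaces one chloride of the SN2-activated dihaloketone (→ 5), and the remaining enolate carbon closes the cyclohexanone ring by 6-exo-tet displacement. Both bonds go to primary carbons, so C1–C8 exists before C8 is quaternary. The tether reaches C1 only on the face it occupies at C5, which makes the bridgeheads cis and, with a symmetric C3 unit, the product meso.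

Step 3
Reactants: 6 meso-(1R,5S)-3-[hydroxy(phenyl)methylidene]-1,5-bis(3-methylbut-2-enyl)bicyclo[3.3.1]nonane-2,4,7,9-tetraone
Product: 10 (1S,5R)-3-[hydroxy(phenyl)methylidene]-8-methylidene-1,5-bis(3-methylbut-2-enyl)bicyclo[3.3.1]nonane-2,4,7,9-tetraone, via dilithium bis-enolate 7 (not isolated), via Mannich base 8 (not isolated), via methiodide 9 (not isolated)
Conditions: C2-symmetric bis(1-phenylethyl)amine·HCl (2.3 equiv) of the handedness that delivers (1S,5R)-10, n-BuLi (4.6 equiv), THF, −78 → 0 → −95 °C; 6, 1 h; CH2=NMe2+ I− (1.3 equiv), −95 → 0 °C; MeI (5 equiv), rt; sat. aq NaHCO3/CH2Cl2, rt; 1 M HCl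
Reagents that add atoms: Eschenmoser's salt (N,N-dimethylmethyleneiminium iodide), C=[N+](C)C.[I-]
Why: Enantioselective deprotonation of a meso ketone by a C2-symmetric chiral lithium amide, followed by Mannich trapping and Hofmann-type elimination (α-methylenation). The first equivalent of amide only turns the chelated enol into the mirror-symmetric lithium trione enolate; the second binds the C7 carbonyl oxygen and removes, through the usual cyclic Li–O/N–H transition state, one of the two stereoelectronically aligned exo-axial protons on C6 and C8, which are enantiotopic because the plane through C3, C7 and C9 is the only symmetry element of 6. The closest known reactions are the enantioselective deprotonations of 4-substituted and cis-3,5-disubstituted cyclohexanones and of tropinone- and granatanone-type bicyclic ketones, with LiCl (formed here from the amine hydrochloride) as the additive that makes external quenching reliable. No ring is closed and no bond to C1 or C5 is made: these two quaternary centres, present as a mirror-image pair, become a defined (1S,5R) pair in one event, and the only controlling element is the reagent. The chemoselectivity is secured by the substrate, since C1 and C5 are quaternary and C3 is fully substituted, so C6–H and C8–H are the only enolisable hydrogens, and the trione enolate is too stabilised to compete for the iminium ion or for MeI. The iminium ion adds to C8 of 7 from the open exo face (this centre is erased again), N-methylation creates the leaving group, and bicarbonate triggers E1cB loss of trimethylamine. Product 10 carries the first of the two C8 methyl carbons in a form that fixes where the second must go.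

Step 4
Reactants: 10 (1S,5R)-3-[hydroxy(phenyl)methylidene]-8-methylidene-1,5-bis(3-methylbut-2-enyl)bicyclo[3.3.1]nonane-2,4,7,9-tetraone
Product: 12 (1S,5R)-3-[hydroxy(phenyl)methylidene]-8,8-dimethyl-1,5-bis(3-methylbut-2-enyl)bicyclo[3.3.1]nonane-2,4,7,9-tetraone, via dilithium enolate 11 (not isolated)
Conditions: LiHMDS (1.05 equiv), THF, −78 °C; L-Selectride (1.1 equiv), −78 °C; MeI (5 equiv), DMPU, −78 → 0 °C; 1 M HCl
Reagents that add atoms: methyl iodide, CI
Why: Reductive alkylation of an enone: after deprotonation of the enol, the hindered borohydride adds hydride 1,4 to the unsubstituted exocyclic terminus, which completes the first methyl group and gives the tetrasubstituted C7–C8 enolate 11 regiospecifically; 11 is then methylated at C8. C6 is never deprotonated, so the broken symmetry is carried over into the gem-dimethyl group, and C8 is not a stereocentre because both its substituents are methyl.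

Step 5
Reactants: 12 (1S,5R)-3-[hydroxy(phenyl)methylidene]-8,8-dimethyl-1,5-bis(3-methylbut-2-enyl)bicyclo[3.3.1]nonane-2,4,7,9-tetraone
Product: 13 (1S,5R)-3-[hydroxy(phenyl)methylidene]-8,8-dimethyl-7-methylidene-1,5-bis(3-methylbut-2-enyl)bicyclo[3.3.1]nonane-2,4,9-trione
Conditions: KOtBu (4 equiv), Ph3PCH3Br (3 equiv), toluene/THF, 0 → 70 °C; 1 M HCl
Reagents that add atoms: methyltriphenylphosphonium bromide (as its ylide), C[P+](c1ccccc1)(c1ccccc1)c1ccccc1.[Br-]
Why: Wittig methylenation: the triketone is inert as its potassium enolate and C9 is shielded by two quaternary carbons, so only C7 reacts; its environment resembles that of 2,2-dimethylcyclohexanone. No stereocentre is formed or touched.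

Step 6
Reactants: 13 (1S,5R)-3-[hydroxy(phenyl)methylidene]-8,8-dimethyl-7-methylidene-1,5-bis(3-methylbut-2-enyl)bicyclo[3.3.1]nonane-2,4,9-trione; 14 1-bromo-2-methylprop-1-ene
Product: 16 (1S,5R,7S)-3-[hydroxy(phenyl)methylidene]-8,8-dimethyl-1,5,7-tris(3-methylbut-2-enyl)bicyclo[3.3.1]nonane-2,4,9-trione (7-endo-prenyl), via bis-boryl adduct 15 (not isolated)
Conditions: 9-BBN-H (2.3 equiv), THF, 0 °C → rt; then 14 (2 equiv), PdCl2(dppf) (5 mol %), 3 M aq NaOH, THF, 60 °C; 1 M HCl
Reagents that add atoms: none
Why: Hydroboration and B-alkyl Suzuki–Miyaura coupling in one flask: the first equivalent of borane is consumed by the enol and masks the triketone as a boron chelate, and the second adds to the only 1,1-disubstituted alkene, much faster than to the trisubstituted prenyl groups, with boron on CH2. The endo face of C7 is closed by the C3 bridge of the twin-chair cage, so hydrogen is delivered from the exo face and the CH2–B arm is forced endo (7S). Coupling of the remote primary C–B bond with 14 completes the prenyl group without touching C7.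

## Compound list

1 | 2,4,6-trihydroxybenzophenone | O=C(c1ccccc1)c1c(O)cc(O)cc1O | starting material
2 | prenyl bromide | CC(C)=CCBr | starting material
3 | [2,4,6-trihydroxy-3,5-bis(3-methylbut-2-enyl)phenyl](phenyl)methanone | O=C(c1ccccc1)c1c(O)c(CC=C(C)C)c(O)c(CC=C(C)C)c1O | intermediate
4 | 1,3-dichloroacetone | O=C(CCl)CCl | starting material
5 | (±)-2-benzoyl-6-(3-chloro-2-oxopropyl)-3,5-dihydroxy-4,6-bis(3-methylbut-2-enyl)cyclohexa-2,4-dien-1-one (racemic, written as free enol) | O=C(c1ccccc1)C1=C(O)C(CC=C(C)C)=C(O)C(CC=C(C)C)(CC(=O)CCl)C1=O | intermediate
6 | meso-(1R,5S)-3-[hydroxy(phenyl)methylidene]-1,5-bis(3-methylbut-2-enyl)bicyclo[3.3.1]nonane-2,4,7,9-tetraone | O=C1C[C@@]2(CC=C(C)C)C(=O)C(=C(O)c3ccccc3)C(=O)[C@](CC=C(C)C)(C2=O)C1 | intermediate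
7 | dilithium salt of 6: C7–C8 enolate plus trione enolate, (1S,5R) | [Li+].[Li+].[O-]C1=C[C@]2(CC=C(C)C)C(=O)C(=C([O-])c3ccccc3)C(=O)[C@](CC=C(C)C)(C1)C2=O | intermediate
8 | (1S,5R)-8-exo-[(dimethylamino)methyl] derivative of 6 (written as free enol) | O=C1C[C@@]2(CC=C(C)C)C(=O)/C(=C(/O)c3ccccc3)C(=O)[C@](CC=C(C)C)(C2=O)[C@@H]1CN(C)C | intermediate
9 | N-methyl iodide of 8 | O=C1C[C@@]2(CC=C(C)C)C(=O)/C(=C(/O)c3ccccc3)C(=O)[C@](CC=C(C)C)(C2=O)[C@@H]1C[N+](C)(C)C.[I-] | intermediate
10 | (1S,5R)-3-[hydroxy(phenyl)methylidene]-8-methylidene-1,5-bis(3-methylbut-2-enyl)bicyclo[3.3.1]nonane-2,4,7,9-tetraone | O=C1C[C@@]2(CC=C(C)C)C(=O)/C(=C(/O)c3ccccc3)C(=O)[C@](CC=C(C)C)(C2=O)C1=C | intermediate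
11 | dilithium salt: 8-methyl C7–C8 enolate plus trione enolate, (1S,5R) | [Li+].[Li+].[O-]C1=C(C)[C@]2(CC=C(C)C)C(=O)C(=C([O-])c3ccccc3)C(=O)[C@](CC=C(C)C)(C1)C2=O | intermediate
12 | (1S,5R)-3-[hydroxy(phenyl)methylidene]-8,8-dimethyl-1,5-bis(3-methylbut-2-enyl)bicyclo[3.3.1]nonane-2,4,7,9-tetraone | O=C1C[C@@]2(CC=C(C)C)C(=O)/C(=C(/O)c3ccccc3)C(=O)[C@](CC=C(C)C)(C2=O)C1(C)C | intermediate
13 | (1S,5R)-3-[hydroxy(phenyl)methylidene]-8,8-dimethyl-7-methylidene-1,5-bis(3-methylbut-2-enyl)bicyclo[3.3.1]nonane-2,4,9-trione | C=C1C[C@@]2(CC=C(C)C)C(=O)/C(=C(/O)c3ccccc3)C(=O)[C@](CC=C(C)C)(C2=O)C1(C)C | intermediate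
14 | 1-bromo-2-methylprop-1-ene | CC(C)=CBr | starting material
15 | (1S,5R,7S)-7-endo-[(9-borabicyclo[3.3.1]nonan-9-yl)methyl] adduct of 13, enol oxygen bound to a second 9-BBN unit | B1(C[C@H]2C[C@@]3(CC=C(C)C)C(=O)/C(=C(/OB4C5CCCC4CCC5)c4ccccc4)C(=O)[C@](CC=C(C)C)(C3=O)C2(C)C)C2CCCC1CCC2 | intermediate
16 | (1S,5R,7S)-3-[hydroxy(phenyl)methylidene]-8,8-dimethyl-1,5,7-tris(3-methylbut-2-enyl)bicyclo[3.3.1]nonane-2,4,9-trione | CC(C)=CC[C@H]1C[C@@]2(CC=C(C)C)C(=O)/C(=C(/O)c3ccccc3)C(=O)[C@](CC=C(C)C)(C2=O)C1(C)C | target

## Step count and least certain steps

Total steps: 6. Longest linear sequence: 6 (1 → 3 → 6 → 10 → 12 → 13 → 16). Compounds 2, 4 and 14 are purchased.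

**Step 3 (key step).**
- Most likely failure: incomplete discrimination between the two enantiotopic exo-axial protons. The substrate enters as a lithium trione enolate, which can form mixed aggregates with the amide and blur its chiral environment. Proton return before trapping would erode the selectivity further.
- Fallback: replace the chiral base by a covalently bound auxiliary. It sets out from 6 and comes back at 8.
- Condensation of 6 with the appropriate enantiomer of 1-amino-2-(methoxymethyl)pyrrolidine (SAMP or RAMP) gives the hydrazone F1.
- Double lithiation with LDA and reaction with Eschenmoser's salt give the aminomethylated hydrazone F2.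
- The auxiliary fixes the absolute configuration of the new α-centre, and the cage allows only exo attack, so only one of the two α-carbons can satisfy both demands.
- Two-phase hydrolysis with aqueous oxalic acid releases the auxiliary and gives 8.

**Step 2.**
- Most likely failure: diversion of the ambident phenolate. It may O-alkylate. Alternatively it may add to the very electrophilic carbonyl group of 4, after which an enolate oxygen closes onto the CH2Cl group (interrupted Feist–Bénary pathway).
- Fallback: use a soft Michael-type C3 unit. It sets out from 3 and comes back at 6.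
- 2-Nitroallyl pivalate F3 is made from nitromethane, formaldehyde and pivaloyl chloride.
- F3 reacts with the phenolate of 3 by addition–elimination and then Michael closure to give the meso 7-nitro cage F4.
- A buffered TiCl3 Nef reaction converts F4 into 6.

**Step 4.**
- Most likely failures: 1,2-reduction of the enone, or proton exchange between enolate 11 and product 12, which would send methylation to C6. Slow alkylation at a carbon next to quaternary C1 gives such exchange time.
- Fallback: bring one methyl group in as a nucleophile and the other as an electrophile at a diazo carbon. It sets out from 6 and comes back at 12.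
- The same amide and 2,2,2-trifluoroethyl trifluoroacetate give the 8-trifluoroacetyl ketone F5.
- Methanesulfonyl azide and Et3N give the 8-diazo-7-ketone F6.
- Trimethylborane (Hooz reaction, on the lithium salt) gives the dimethylboron enolate F7 by B→C methyl migration with loss of nitrogen.
- MeLi and then MeI convert F7 into 12.

**Step 5.**
- Most likely failure: enolisation of C7 towards C6 by the basic ylide, or slow oxaphosphetane formation next to the axial C8 methyl group. Either would stall the conversion.
- Fallback: a Peterson sequence. It sets out from 12 and comes back at 13.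
- Me3SiCH2Li/CeCl3 adds from the exo face to give the β-hydroxysilane F8.
- KH or HF·pyridine eliminates F8 to 13.

**Step 6.**
- Most likely failure: slow transmetalation of the congested endo CH2–B arm, which can be held by a neighbouring enolate oxygen. Prolonged heating would then allow protodeboronation or slow hydroboration of the prenyl groups by excess borane.
- Fallback: replace the palladium coupling by a cuprate displacement. It sets out from 15 and comes back at 16.
- Sodium perborate oxidises 15 to the endo primary alcohol F9.
- PPh3, imidazole and I2 give the endo iodide F10.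
- Lithium bis(2-methylprop-1-enyl)cuprate, in excess to allow for the acidic enol, gives 16.

## Further compounds

F1 | step 3 | SAMP or RAMP hydrazone of 6 (auxiliary drawn without its configuration here and in F2) | COCC1CCCN1N=C1C[C@@]2(CC=C(C)C)C(=O)C(=C(O)c3ccccc3)C(=O)[C@](CC=C(C)C)(C2=O)C1
F2 | step 3 | 8-exo-[(dimethylamino)methyl] SAMP or RAMP hydrazone | COCC1CCCN1N=C1C[C@@]2(CC=C(C)C)C(=O)C(=C(O)c3ccccc3)C(=O)[C@](CC=C(C)C)(C2=O)[C@@H]1CN(C)C
F3 | step 2 | 2-nitroallyl pivalate | C=C(COC(=O)C(C)(C)C)[N+](=O)[O-]
F4 | step 2 | meso 7-exo-nitro-3-[hydroxy(phenyl)methylidene]-1,5-bis(3-methylbut-2-enyl)bicyclo[3.3.1]nonane-2,4,9-trione | O=[N+]([O-])[C@@H]1C[C@@]2(CC=C(C)C)C(=O)C(=C(O)c3ccccc3)C(=O)[C@](CC=C(C)C)(C2=O)C1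
F5 | step 4 | (1S,5R)-8-trifluoroacetyl derivative of 6 (enol form) | OC1=C(C(=O)C(F)(F)F)[C@]2(CC=C(C)C)C(=O)/C(=C(\O)c3ccccc3)C(=O)[C@](CC=C(C)C)(C1)C2=O
F6 | step 4 | (1S,5R)-8-diazo derivative of 6 | O=C1C[C@@]2(CC=C(C)C)C(=O)/C(=C(/O)c3ccccc3)C(=O)[C@](CC=C(C)C)(C2=O)C1=[N+]=[N-]
F7 | step 4 | (1S,5R)-8-methyl C7–C8 dimethylboron enolate | CB(C)OC1=C(C)[C@]2(CC=C(C)C)C(=O)/C(=C(\O)c3ccccc3)C(=O)[C@](CC=C(C)C)(C1)C2=O
F8 | step 5 | 7-endo-hydroxy-7-exo-[(trimethylsilyl)methyl] adduct of 12 | C[Si](C)(C)C[C@]1(O)C[C@@]2(CC=C(C)C)C(=O)/C(=C(/O)c3ccccc3)C(=O)[C@](CC=C(C)C)(C2=O)C1(C)C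
F9 | step 6 | (1S,5R,7S)-7-endo-hydroxymethyl cage | OC[C@H]1C[C@@]2(CC=C(C)C)C(=O)/C(=C(/O)c3ccccc3)C(=O)[C@](CC=C(C)C)(C2=O)C1(C)C
F10 | step 6 | (1S,5R,7S)-7-endo-iodomethyl cage | IC[C@H]1C[C@@]2(CC=C(C)C)C(=O)/C(=C(/O)c3ccccc3)C(=O)[C@](CC=C(C)C)(C2=O)C1(C)C
A1 | alternative 1 | 1-methoxy-3,3-dimethyl-2,4,6-tris(3-methylbut-2-enyl)cyclohex-1-ene (C6 epimers) | CC(C)=CC[C@@H]1CC(CC=C(C)C)C(OC)=C(CC=C(C)C)C1(C)C
A2 | alternative 1 | 7-exo epimer of 16 | CC(C)=CC[C@@H]1C[C@@]2(CC=C(C)C)C(=O)/C(=C(/O)c3ccccc3)C(=O)[C@](CC=C(C)C)(C2=O)C1(C)C
A3 | alternative 2 | 2-benzoyl-3,5-dihydroxy-6-(2-isopropenyl-5-methylhex-4-enyl)-4,6-bis(3-methylbut-2-enyl)cyclohexa-2,4-dien-1-one, C5 and C7 as in 16 | O=C(c1ccccc1)C1=C(O)C(CC=C(C)C)=C(O)[C@@](CC=C(C)C)(C[C@H](CC=C(C)C)C(C)=C)C1=O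
A4 | alternative 3 | 7-exo-formyl-8,8-dimethyl cage | O=C[C@@H]1C[C@@]2(CC=C(C)C)C(=O)/C(=C(/O)c3ccccc3)C(=O)[C@](CC=C(C)C)(C2=O)C1(C)C
A5 | alternative 3 | 2-(acetoxymethyl)-3-methylbut-2-enal | CC(=O)OCC(C=O)=C(C)C
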